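X + E → J, E + J → G and G ⇌ D pass the X along, and E → Q never touches it, so X, J, G and D, as fractions of the charge, sum to one at any moment.

the same everywhere: X 0.050 M
- alpha: E 0.065 M; run made earlier
- gamma: E 0.13 M; run made earlier
- beta: E 0.19 M; run made earlier
- red: E 0.0750 M; time 8.0 d
- green: E 0.200 M; time 8.0 d

| run | time / d | G / % | X / % |
|---|---|---|---|
| alpha | 0.625 | 5.4 | 50.3 |
| alpha | 1.25 | 10.9 | 32.8 |
| alpha | 2.50 | 16.4 | 21.7 |
| alpha | 4.00 | 19.2 | 14.2 |
| alpha | 8.00 | 22.5 | 11.9 |
| gamma | 0.625 | 16.4 | 24.1 |
| gamma | 2.08 | 40.4 | 4.7 |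
| gamma | 4.00 | 49.3 | 1.5 |
| gamma | 6.00 | 54.9 | 0 |
| gamma | 8.00 | 55.9 | 0 |
| beta | 0.625 | 30.2 | 10.8 |
| beta | 1.25 | 46.2 | 1.5 |
| beta | 2.50 | 56.3 | 0 |
| beta | 4.00 | 60.2 | 0 |
| beta | 8.00 | 61.2 | 0 |

(scatter of a reading: 1 percentage point)

- steps thought possible: X + E -> J; E + J -> G; E -> Q; G <-> D

- which of these holds the largest part of the X at the end of red (J / G / X)
- which of these holds the largest part of the X at the end of green (J / G / X)
- amount of G at the end of green, in percent of the X charged

*What stands nearly still?* In beta, G moved by 1 percentage point between 4.00 d and 8.00 d, which is the size of the scatter.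

*Is E short there?* No: taking X to G or D costs two equivalents of E, and beta received 3.80.

*So where is the charge?* X reads 0% and I take J as near zero, so G and D hold the charge between them. G's share of that pair, the plateau share, is then the reading 61.2%.

*But gamma ends at 55.9%. Why trust beta?* Gamma received 2.60 equivalents, fewer than beta. With X at 0%, I read its gap through the share as J of 8.66%.

*And your commitment?* Green receives 4.00 equivalents, more than beta, so I put G at the plateau share, the largest holder. For alpha, where E is the limiting reagent, the share and the sum give J of 51.3%. Red's 1.50 equivalents lie close to alpha's 1.30, so I say J for red.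

The forecast gives J for red, G for green and G of 61.5% (59.5% to 64%), on the ground that “G must be equilibrated with D”.

The flask gives J for red, G for green and G of 60.6% in green.

    X + E → J (k = 0.940 M⁻¹ h⁻¹)
    E + J → G (k = 0.400 M⁻¹ h⁻¹)
    E → Q (k = 1.20 × 10⁻⁴ h⁻¹)
    G ⇌ D (K = 0.650, k = 0.0650 h⁻¹)

In green, the half-life of G by the forward G → D step alone at 0.167 d is 0.44 d, shorter than the 8.0 d of the run. Backward turnover of that step in green stands at 94% of the forward one, and the plateau share of what X (0%) and J (0.0465%) leave at 8.00 d is 61.2%. In a neighbouring flask, green with 0.050 M of E, X (24.0%) and J (53.1%) leave 22.9% for the pair, so the share gives 14.0%, and that flask holds G of 13.9%.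

The runs come from a simulation for an exercise; scatter was added.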